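## Structural features

The target is a 1,2,3,4-tetrasubstituted cyclobutane (ring A). Ca and Cc carry 4-hydroxy-3-methoxyphenyl groups; Cb and Cd carry carboxyl groups, each esterified at O–C6 of a cis-fused octahydrocyclopenta[c]pyridine (N-methylpiperidine ring B fused along C4a–C7a to cyclopentane ring C). On ring A the two aryl groups are cis, the Cb carboxyl is trans to both and the Cd carboxyl is cis to both. The core alone therefore has a mirror plane through Cb and Cd, and all chirality lies in the two bicyclic units. Each unit has five contiguous stereocentres (C4, C4a, C7a, C7, C6; 4R,4aR,7R,7aS, both C-methyls on the convex face). The units differ only at C6: the Cb ester oxygen is cis to the C7 methyl (6S), the Cd ester oxygen is trans to it (6R). Fragile points are the free phenols (oxidation, competing nucleophiles), Cd–H (α to a carbonyl and flanked by two cis aryl groups, so epimerisation is downhill), the strained ring with two benzylic bonds (cleavage to two cinnamates), the two tertiary amines and the two secondary-alkyl esters. The real difficulty is the ring A pattern, which is not that of a head-to-tail cinnamate photodimer (aryls trans), together with telling Cb from Cd and attaching C6-epimeric alcohols to them. The key step exploits the Cd–Cc bond: Cd is α to an ester and Cc is benzylic, and the chain Cd(CO2R)–Ca(Ar)–Cb(CO2R)–Cc(Ar) is C2–C3–C4–C5 of a 3,5-diarylpyrrolidine-2,4-dicarboxylate, an azomethine ylide cycloadduct without its nitrogen.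

## Logic of the disconnections

**29 ⇒ 28.** The two phenolic O–H bonds are replaced by O–benzyl bonds. Free phenols would be oxidised by trivalent iodine and would compete as nucleophiles in the alkylative esterification. The last step must then cleave two aryl benzyl ethers without touching the esters, the amines or ring A.

**28 ⇒ 27 + 25.** The alkyl–oxygen bond C6–O of the Cd ester is cut, with inversion in the forward sense. The Cd carboxyl is crowded and its α-CH is epimerisable, so it should act only as a nucleophile and never as an activated acyl group. The cut also draws the 6R ester from the same alcohol that serves the 6S ester. The forward step must achieve SN2 displacement at a secondary cyclopentyl carbon by a hindered carboxylate in preference to elimination.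

**27 ⇒ 26 ⇒ 10 + 25.** The acyl–oxygen bond of the Cb ester is cut (retention at C6), and the Cd acid is masked as its tert-butyl ester. The target reduces to two equivalents of 25 and the half-ester 10, whose carboxyls are distinguishable. The forward steps need acylation of a secondary alcohol by an acid that has no reason to epimerise, and acidolysis of the tert-butyl group in the presence of benzyl aryl ethers and electron-rich arenes.

**10 ⇒ 9.** The O–methyl bond of the Cb ester is cut. The methyl ester lies on the face that carries no aryl group and must be saponified while the tert-butyl ester stays.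

**9 ⇒ 6 (key).** The Cd–Cc bond is cut and NH is placed between the two carbons. A strained ring with four stereocentres becomes a pyrrolidine that a cycloaddition assembles in one step. The forward step must remove nitrogen with retention at both carbons and without fragmentation. Because 9 is meso, 6 may be racemic. The methyl/tert-butyl pair and the benzyl ethers of 6 are kept, since they serve the later unmasking order.

**6 ⇒ 5 + 2.** The C2–C3 and C4–C5 bonds of the pyrrolidine ring are cut (retro-1,3-dipolar cycloaddition). Two bonds and four stereocentres go back to an imine and an E-cinnamate. The forward step must be exo-selective (C4 ester away from the C2 and C5 substituents) and regioselective (aryl-bearing alkene carbon to C3).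

**5 ⇒ 3 + 4; 2 ⇒ 1.** The C=N bond and the O–benzyl bond are cut. Both lead to purchasable materials by routine condensation and etherification.

**25 ⇒ 24 ⇒ 23.** The N–CH3 group is traced to an N–CO2CH3 group and the C6–H bond to a ketone. Nitrogen stays non-basic through the cobalt chemistry, and the carbamate carbon becomes the N-methyl carbon. Hydride must arrive at C6 anti to the C7 methyl.

**23 ⇒ 21.** The C7a–H and C7–H bonds are cut. The forward hydrogenation must give the cis ring fusion, and C7, being α to the ketone, can be corrected by equilibration.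

**21 ⇒ 19.** The C4a–C7a, C5–C6 and C6–C7 bonds are cut. Both rings fall back to an acyclic enyne with one stereocentre plus carbon monoxide. The forward step needs 1,2-induction from C4 to C4a.

**19 ⇒ 18 ⇒ 16 + 17.** The N–C(=O) bond and the N–C3 bond are cut. The amine displacement must not touch the allylic stereocentre.

**16 ⇒ 15 ⇒ 14 ⇒ 13 ⇒ 12 ⇒ 11.** The sulfonate, the silyl ether and the C4a=C5 double bond are traced back. The hydroxymethyl arm of 11 becomes C3 and its ester arm becomes the vinyl group (C4a, C5), so the S enantiomer of 11 gives 4R. The α-stereocentre must survive the aldehyde stage.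

## Other disconnections considered

**Alternative 1:** The cut runs through rings B and C. C4a–C7a, C5–C6 and C6–C7 are broken, giving the N-methyl enyne A1 (N-methyl-N-[(R)-2-methylbut-3-en-1-yl]but-2-yn-1-amine) and a carbonyl unit. In the forward sense Co2(CO)8 would turn A1 into the bicyclic enone A2 in one operation, with C4a set by the purchased C4 stereocentre.
- In favour: three skeletal bonds and two rings per step, every carbon of the amine in place, one bought stereocentre.
- Against as the strategic step here: it addresses only the alcohol half. It leaves the ring A pattern, the Cb/Cd differentiation and the C6 epimer pair unsolved, and A2 still needs C7a, C7 and C6 set afterwards. A free tertiary amine is also a doubtful spectator for cobalt carbonyl chemistry.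
- Comparison: on bonds and rings per step A1 → A2 is the better of the two (three bonds and two rings against one bond and one ring). On step economy the N-methyl variant is one step shorter than the carbamate variant used here, since no LiAlH4 step is needed. On stereochemical leverage the nitrogen deletion is stronger, because it carries four stereocentres into a ring that cannot be bought. The chosen route uses the same annulation, in carbamate form, as a supporting step (step 13), so the two ideas are complementary.

**Alternative 2:** The cut is the Cb–Ca bond of ring A (C3–C6 of a pyranone), followed by the two aryl–carbon bonds at Ca and Cc. Forward, irradiation of the pyranone A3 (tert-butyl coumalate) would close it disrotatorily to the bicyclic lactone A4. Hydrogenation with hydrogenolysis of the allylic C–O bond would give the cis half-ester A5. Its free carboxyl would carry a directing amide for two Pd(OAc)2-catalysed C–H arylations with the aryl iodide A6, and one carboxyl-bearing carbon would then be epimerised.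
- In favour: no nitrogen to delete, so no biradical and no fragmentation; no trivalent iodine near electron-rich arenes; both aryl groups come from one iodide. Directed arylation places both aryls cis to a carboxyl by design, and on this point the alternative is the equal of the chosen plan.
- Against here: the second arylation must go onto an already crowded face. Both carboxyl carbons are then cis to both aryls and only one may be epimerised. The directing amide must be cleaved at a hindered carbonyl, and A3 must first be made from coumalic acid.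
- Comparison: the mechanism is electrocyclisation plus a divalent/tetravalent palladium C–H cycle, against cycloaddition plus radical-pair collapse. Stereochemistry is installed stepwise on the ring instead of being transferred in one event. The estimated count to a half-ester of the type of 10 is about seven or eight steps against five. In oxidant safety and likely scalability of ring formation the alternative is the better.

**Alternative 3:** The cut is the C1–C7a bond of ring B. The precursor is the 4-substituted 2-methylcyclopent-2-enone A7, whose side chain ends in N(CH3)CH2SiMe3. Forward, single-electron oxidation of the amine (for example with photoexcited 9,10-dicyanoanthracene) and loss of silicon would give the α-amino radical. This adds 6-exo-trig to the enone β-carbon, and the enolate is protonated at C7 to give the cis-fused ketone A8.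
- In favour: the step sets C7a (cis fusion enforced by the tether) and C7 together and delivers the saturated N-methyl ketone directly. It avoids both the hydrogenation of a tetrasubstituted enone and the carbamate reduction; on these points it is the better.
- Against here: A7 needs two adjacent stereocentres (C4 and C4a) fixed on a cyclopentenone before the key step, which is longer than making the enyne 19. Like Alternative 1, it does nothing for ring A.
- Comparison: it forms one ring and one bond and sets two stereocentres. The chosen key step forms one ring and one bond, sets none and preserves four. The two are of equal mechanistic risk (both radical). Overall step economy is probably no better once A7 is counted.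

Key step: step 4

Remark on the chemistry: the configurations of 6 and 9 were re-derived from the target (retention maps pyrrolidine C2, C3, C4, C5 onto Cd, Ca, Cb, Cc) and need no correction. Because 9 and 10 are meso, 6 to 8 are carried as racemates and their SMILES show one enantiomer.

## Route

Step 1
Reactants: 1 methyl (E)-ferulate
Product: 2 methyl (E)-3-[4-(benzyloxy)-3-methoxyphenyl]acrylate
Conditions: BnBr, K2CO3, DMF, rt → 50 °C
Reagents that add atoms: benzyl bromide, BrCc1ccccc1
Why: Williamson etherification of the phenoxide; the ester and the E-alkene are inert to K2CO3. Benzyl is chosen because it survives trivalent iodine, LiOH, CF3CO2H and the Mitsunobu reaction and leaves by hydrogenolysis.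

Step 2
Reactants: 3 4-(benzyloxy)-3-methoxybenzaldehyde; 4 tert-butyl glycinate
Product: 5 tert-butyl (E)-N-[4-(benzyloxy)-3-methoxybenzylidene]glycinate
Conditions: MgSO4, CH2Cl2, rt
Reagents that add atoms: none
Why: Imine condensation driven by removal of water; aryl aldimines of glycinates form as the E isomers and are used without chromatography.

Step 3
Reactants: 5 tert-butyl (E)-N-[4-(benzyloxy)-3-methoxybenzylidene]glycinate; 2 methyl (E)-3-[4-(benzyloxy)-3-methoxyphenyl]acrylate
Product: 6 2-tert-butyl 4-methyl (2S*,3S*,4R*,5R*)-3,5-bis[4-(benzyloxy)-3-methoxyphenyl]pyrrolidine-2,4-dicarboxylate (racemic exo adduct; C2 ester and both aryl groups on one face; C4 ester on the other)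
Conditions: Cu(CH3CN)4PF6 (5 mol %), rac-BINAP (5.5 mol %), Et3N (20 mol %), THF, 0 °C → rt
Reagents that add atoms: none
Why: 1,3-dipolar cycloaddition of the N,O-chelated, W-shaped copper azomethine ylide; the ylide geometry fixes C2/C5 cis, the E-alkene fixes C3/C4 trans, and the ylide α-carbon attacks the β-carbon of the cinnamate so the aryl lands on C3. The bulky bisphosphine on tetrahedral monovalent copper should turn the dipolarophile ester away from the metal (exo), which puts the C3 aryl cis to the C2 ester and the C5 aryl; an achiral outcome suffices because step 4 gives a meso product.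

Step 4
Reactants: 6 2-tert-butyl 4-methyl (2S*,3S*,4R*,5R*)-3,5-bis[4-(benzyloxy)-3-methoxyphenyl]pyrrolidine-2,4-dicarboxylate
Product: 9 1-tert-butyl 3-methyl 2,4-bis[4-(benzyloxy)-3-methoxyphenyl]cyclobutane-1,3-dicarboxylate (meso; aryl groups cis; tert-butyl ester cis to both; methyl ester trans to both), via 1,1-diazene 7 (not isolated), via 1,4-biradical 8 (not isolated)
Conditions: PhI(OH)OTs (2.5 equiv), NH2CO2NH4 (8 equiv), CF3CH2OH, 80 °C
Reagents that add atoms: none
Why: Ammonia released from ammonium carbamate is oxidised by the trivalent-iodine reagent to an electrophilic iodonitrene, which aminates the ring nitrogen of 6 and, after a second two-electron oxidation, leaves the 1,1-diazene 7. Loss of dinitrogen from 7 gives the singlet 1,4-biradical 8, benzylic at the carbon that becomes Cc and ester-stabilised at the carbon that becomes Cd. The cyclobutane closes by recombination of the two radical termini, which forms the Cd–Cc bond. The closest known reaction type is the iodonitrene-mediated contraction of polysubstituted pyrrolidines to cyclobutanes, a relative of the oxidative deamination of N-amino heterocycles through isodiazenes. No new stereocentre arises: the two carbons that lose nitrogen keep their configuration because collapse of the singlet pair is faster than bond rotation, so the 2,3-cis/3,4-trans/4,5-trans pattern of 6 becomes the aryl-cis, ester-trans pattern of 9. The selectivity needed is ring closure over β-scission of 8 into two cinnamates and over rotation; the short lifetime of the singlet pair in hot trifluoroethanol and the substituent on every carbon of the chain work for it. The benzyl ethers keep the arenes from reacting as phenols, and the excess carbamate buffers the sulfonic acid so that the tert-butyl ester survives. Since 9 has a mirror plane through Cb and Cd, both enantiomers of 6 converge on it.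

Step 5
Reactants: 9 1-tert-butyl 3-methyl 2,4-bis[4-(benzyloxy)-3-methoxyphenyl]cyclobutane-1,3-dicarboxylate
Product: 10 3-(tert-butoxycarbonyl)-2,4-bis[4-(benzyloxy)-3-methoxyphenyl]cyclobutane-1-carboxylic acid (meso; acid trans to both aryl groups)
Conditions: LiOH, THF–MeOH–H2O, rt → 40 °C; then 1 M HCl to pH 3, 0 °C
Reagents that add atoms: lithium hydroxide (its oxygen ends in the carboxyl group), [Li+].[OH-]
Why: Saponification of the methyl ester, which sits alone on the aryl-free face, while the tert-butyl ester resists hydroxide. Cb already has its favoured trans arrangement and LiOH does not enolise the tert-butyl ester at Cd, so no epimerisation is expected.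

Step 6
Reactants: 11 methyl (S)-3-hydroxy-2-methylpropanoate
Product: 12 methyl (S)-3-[(tert-butyldiphenylsilyl)oxy]-2-methylpropanoate
Conditions: t-BuPh2SiCl, imidazole, DMF, rt
Reagents that add atoms: tert-butyl(chloro)diphenylsilane, CC(C)(C)[Si](Cl)(c1ccccc1)c1ccccc1
Why: Silylation of the primary alcohol; the bulky silyl ether makes the next intermediates non-volatile and tolerates i-Bu2AlH and the ylide.

Step 7
Reactants: 12 methyl (S)-3-[(tert-butyldiphenylsilyl)oxy]-2-methylpropanoate
Product: 13 (S)-3-[(tert-butyldiphenylsilyl)oxy]-2-methylpropanal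
Conditions: i-Bu2AlH (1.1 equiv), CH2Cl2, −78 °C; aq. KNaC4H4O6
Reagents that add atoms: none
Why: Partial reduction of the ester through a tetrahedral aluminium hemiacetal that is stable at −78 °C and collapses only on work-up. The α-stereocentre is kept if the aldehyde is used at once without chromatography.

Step 8
Reactants: 13 (S)-3-[(tert-butyldiphenylsilyl)oxy]-2-methylpropanal
Product: 14 (R)-tert-butyl[(2-methylbut-3-en-1-yl)oxy]diphenylsilane
Conditions: Ph3PCH3Br, KN(SiMe3)2, THF, 0 °C; then 13, −78 → 0 °C
Reagents that add atoms: methyltriphenylphosphonium bromide, C[P+](c1ccccc1)(c1ccccc1)c1ccccc1.[Br-]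
Why: Wittig methylenation; the non-stabilised ylide adds to the aldehyde faster than it deprotonates the hindered α-CH at low temperature. The descriptor changes from S to R only through the priority rules.

Step 9
Reactants: 14 (R)-tert-butyl[(2-methylbut-3-en-1-yl)oxy]diphenylsilane
Product: 15 (R)-2-methylbut-3-en-1-ol
Conditions: Bu4NF, THF, 0 °C → rt
Reagents that add atoms: none
Why: Fluoride cleavage of the silyl ether; the volatile alcohol is kept in solution after cold concentration and taken straight into step 10.

Step 10
Reactants: 15 (R)-2-methylbut-3-en-1-ol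
Product: 16 (R)-2-methylbut-3-en-1-yl 4-methylbenzenesulfonate
Conditions: TsCl, Et3N, DMAP (cat.), CH2Cl2, 0 °C → rt
Reagents that add atoms: 4-methylbenzenesulfonyl chloride, Cc1ccc(S(=O)(=O)Cl)cc1
Why: Sulfonylation of the primary alcohol gives a non-volatile electrophile; the stereocentre is not involved.

Step 11
Reactants: 16 (R)-2-methylbut-3-en-1-yl 4-methylbenzenesulfonate; 17 but-2-yn-1-amine
Product: 18 N-[(R)-2-methylbut-3-en-1-yl]but-2-yn-1-amine
Conditions: 17 (5 equiv), MeCN, 60 °C
Reagents that add atoms: none
Why: SN2 displacement of the primary sulfonate by the neutral amine; the excess amine suppresses dialkylation and is too weak a base for elimination to the diene. The adjacent stereocentre is untouched.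

Step 12
Reactants: 18 N-[(R)-2-methylbut-3-en-1-yl]but-2-yn-1-amine
Product: 19 methyl (but-2-yn-1-yl)[(R)-2-methylbut-3-en-1-yl]carbamate
Conditions: ClCO2Me, Et3N, CH2Cl2, 0 °C
Reagents that add atoms: methyl chloroformate, COC(=O)Cl
Why: N-acylation; the carbamate removes the basicity that cobalt carbonyls tolerate poorly, its planar nitrogen helps the chain to fold, and its carbonyl carbon is the latent N-methyl carbon.

Step 13
Reactants: 19 methyl (but-2-yn-1-yl)[(R)-2-methylbut-3-en-1-yl]carbamate
Product: 21 methyl (4R,4aR)-4,7-dimethyl-6-oxo-1,3,4,4a,5,6-hexahydro-2H-cyclopenta[c]pyridine-2-carboxylate, via alkyne–Co2(CO)6 complex 20 (not isolated)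
Conditions: Co2(CO)8 (1.1 equiv), CH2Cl2, rt; then N-methylmorpholine N-oxide (8 equiv), 0 °C → rt
Reagents that add atoms: dicobalt octacarbonyl (source of the ring carbonyl), [Co].[Co].[C-]#[O+].[C-]#[O+].[C-]#[O+].[C-]#[O+].[C-]#[O+].[C-]#[O+].[C-]#[O+].[C-]#[O+]
Why: Intramolecular Pauson–Khand reaction, a known ring closure for N-acyl and N-sulfonyl 1,7-enynes: alkene insertion, CO insertion and reductive elimination form C4a–C7a, C6–C7 and C5–C6, and the internal alkyne places its methyl on C7. In the chair-like insertion transition state the C4 methyl is pseudo-equatorial, which should set C4a with the C4 methyl trans to C5.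

Step 14
Reactants: 21 methyl (4R,4aR)-4,7-dimethyl-6-oxo-1,3,4,4a,5,6-hexahydro-2H-cyclopenta[c]pyridine-2-carboxylate
Product: 23 methyl (4R,4aR,7R,7aS)-4,7-dimethyl-6-oxooctahydro-2H-cyclopenta[c]pyridine-2-carboxylate (cis-fused; both C-methyls on the convex face), via C7-epimeric ketone 22 (not isolated)
Conditions: H2 (1 atm), 10% Pd/C, EtOAc, rt; filter; then K2CO3 (cat.), MeOH, rt
Reagents that add atoms: none
Why: Heterogeneous hydrogenation adds H2 syn to C7 and C7a from the face that carries H4a, the usual course for ring-fused cyclopentenones, giving the cis fusion and first the ketone 22 with its C7 methyl on the concave face. Base equilibration through the enolate then moves that methyl to the convex face, trans to C1.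

Step 15
Reactants: 23 methyl (4R,4aR,7R,7aS)-4,7-dimethyl-6-oxooctahydro-2H-cyclopenta[c]pyridine-2-carboxylate
Product: 24 methyl (4R,4aR,6S,7R,7aS)-6-hydroxy-4,7-dimethyloctahydro-2H-cyclopenta[c]pyridine-2-carboxylate
Conditions: LiBH(s-Bu)3, THF, −78 °C; then aq. NaOH, H2O2, 0 °C
Reagents that add atoms: none
Why: A bulky trialkylborohydride attacks a 2,3-trans-disubstituted cyclopentanone anti to the α-substituent, here the C7 methyl, so the hydroxyl should emerge cis to that methyl (6S). The carbamate is inert at −78 °C.

Step 16
Reactants: 24 methyl (4R,4aR,6S,7R,7aS)-6-hydroxy-4,7-dimethyloctahydro-2H-cyclopenta[c]pyridine-2-carboxylate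
Product: 25 (4R,4aR,6S,7R,7aS)-2,4,7-trimethyloctahydro-1H-cyclopenta[c]pyridin-6-ol
Conditions: LiAlH4, THF, reflux; aq. NaOH work-up
Reagents that add atoms: none
Why: LiAlH4 reduces the methyl carbamate to the N-methyl amine; no stereocentre is involved and the alcohol is carried as its alkoxide.

Step 17
Reactants: 10 3-(tert-butoxycarbonyl)-2,4-bis[4-(benzyloxy)-3-methoxyphenyl]cyclobutane-1-carboxylic acid; 25 (4R,4aR,6S,7R,7aS)-2,4,7-trimethyloctahydro-1H-cyclopenta[c]pyridin-6-ol
Product: 26 1-tert-butyl 3-[(4R,4aR,6S,7R,7aS)-2,4,7-trimethyloctahydro-1H-cyclopenta[c]pyridin-6-yl] 2,4-bis[4-(benzyloxy)-3-methoxyphenyl]cyclobutane-1,3-dicarboxylate (ring A as in 9)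
Conditions: DIC, DMAP, CH2Cl2, 0 °C → rt
Reagents that add atoms: none
Why: Steglich esterification; the C6–O bond is not touched, so the ester oxygen stays cis to the C7 methyl, and the Cb acid has no driving force to epimerise on activation. Because 10 has a mirror plane through Cb and Cd, the single-enantiomer alcohol gives one diastereomer.

Step 18
Reactants: 26 1-tert-butyl 3-[(4R,4aR,6S,7R,7aS)-2,4,7-trimethyloctahydro-1H-cyclopenta[c]pyridin-6-yl] 2,4-bis[4-(benzyloxy)-3-methoxyphenyl]cyclobutane-1,3-dicarboxylate
Product: 27 2,4-bis[4-(benzyloxy)-3-methoxyphenyl]-3-{[(4R,4aR,6S,7R,7aS)-2,4,7-trimethyloctahydro-1H-cyclopenta[c]pyridin-6-yl]oxycarbonyl}cyclobutane-1-carboxylic acid (acid at Cd; cis to both aryl groups)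
Conditions: CF3CO2H–CH2Cl2 (1:4), Et3SiH, 0 °C → rt; then pH 7 buffer
Reagents that add atoms: none
Why: Acidolysis of the tert-butyl ester by alkyl–oxygen cleavage, which is indifferent to the crowding at Cd and does not involve Cd–H. The silane reduces the tert-butyl cation before it can alkylate the dialkoxyarenes, and benzyl aryl ethers and the Cb ester withstand dilute acid at this temperature.

Step 19
Reactants: 27 2,4-bis[4-(benzyloxy)-3-methoxyphenyl]-3-{[(4R,4aR,6S,7R,7aS)-2,4,7-trimethyloctahydro-1H-cyclopenta[c]pyridin-6-yl]oxycarbonyl}cyclobutane-1-carboxylic acid; 25 (4R,4aR,6S,7R,7aS)-2,4,7-trimethyloctahydro-1H-cyclopenta[c]pyridin-6-ol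
Product: 28 1-[(4R,4aR,6R,7R,7aS)-2,4,7-trimethyloctahydro-1H-cyclopenta[c]pyridin-6-yl] 3-[(4R,4aR,6S,7R,7aS)-2,4,7-trimethyloctahydro-1H-cyclopenta[c]pyridin-6-yl] 2,4-bis[4-(benzyloxy)-3-methoxyphenyl]cyclobutane-1,3-dicarboxylate (ring A as in 9; the 6R ester on Cd)
Conditions: PPh3, DIAD, THF, 0 °C → rt
Reagents that add atoms: none
Why: Mitsunobu esterification: the hydroxyl of 25 is activated as an alkoxyphosphonium ion and displaced by the Cd carboxylate with inversion (SN2), which puts the new ester oxygen trans to the C7 methyl (6R). The acid acts only as a nucleophile, so Cd cannot epimerise through a ketene or an enol.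

Step 20
Reactants: 28 the bis(benzyl ether) diester from step 19
Product: 29 target, 1-[(4R,4aR,6R,7R,7aS)-2,4,7-trimethyloctahydro-1H-cyclopenta[c]pyridin-6-yl] 3-[(4R,4aR,6S,7R,7aS)-2,4,7-trimethyloctahydro-1H-cyclopenta[c]pyridin-6-yl] 2,4-bis(4-hydroxy-3-methoxyphenyl)cyclobutane-1,3-dicarboxylate
Conditions: H2 (1 atm), 10% Pd/C, MeOH–EtOAc, AcOH, rt; then aq. NaHCO3
Reagents that add atoms: none
Why: Hydrogenolysis of the two benzyl aryl ethers; alkyl esters, the aryl-substituted cyclobutane and the amines are inert at 1 atm and room temperature, and acetic acid keeps the amines protonated so that they do not slow the catalyst.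

## Compound list

1 | methyl (E)-ferulate | COc1cc(/C=C/C(=O)OC)ccc1O | starting material
2 | methyl (E)-3-[4-(benzyloxy)-3-methoxyphenyl]acrylate | COc1cc(/C=C/C(=O)OC)ccc1OCc1ccccc1 | intermediate
3 | 4-(benzyloxy)-3-methoxybenzaldehyde | COc1cc(C=O)ccc1OCc1ccccc1 | starting material
4 | tert-butyl glycinate | NCC(=O)OC(C)(C)C | starting material
5 | tert-butyl (E)-N-[4-(benzyloxy)-3-methoxybenzylidene]glycinate | COc1cc(/C=N/CC(=O)OC(C)(C)C)ccc1OCc1ccccc1 | intermediate
6 | 2-tert-butyl 4-methyl (2S*,3S*,4R*,5R*)-3,5-bis[4-(benzyloxy)-3-methoxyphenyl]pyrrolidine-2,4-dicarboxylate (racemate) | COc1cc([C@@H]2[C@@H](C(=O)OC)[C@H](c3ccc(OCc4ccccc4)c(OC)c3)N[C@@H]2C(=O)OC(C)(C)C)ccc1OCc1ccccc1 | intermediate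
7 | 1,1-diazene of 6 (not isolated) | COc1cc([C@@H]2[C@@H](C(=O)OC)[C@H](c3ccc(OCc4ccccc4)c(OC)c3)[N+](=[N-])[C@@H]2C(=O)OC(C)(C)C)ccc1OCc1ccccc1 | intermediate
8 | 1-tert-butyl 3-methyl 2,4-bis[4-(benzyloxy)-3-methoxyphenyl]butane-1,4-diyl-1,3-dicarboxylate, 1,4-biradical (not isolated) | COc1cc([C@@H]([CH]C(=O)OC(C)(C)C)[C@@H](C(=O)OC)[CH]c2ccc(OCc3ccccc3)c(OC)c2)ccc1OCc1ccccc1 | intermediate
9 | 1-tert-butyl 3-methyl 2,4-bis[4-(benzyloxy)-3-methoxyphenyl]cyclobutane-1,3-dicarboxylate (meso; aryls cis, tert-butyl ester cis to both, methyl ester trans to both) | COc1cc([C@@H]2[C@@H](C(=O)OC)[C@H](c3ccc(OCc4ccccc4)c(OC)c3)[C@@H]2C(=O)OC(C)(C)C)ccc1OCc1ccccc1 | intermediate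
10 | 3-(tert-butoxycarbonyl)-2,4-bis[4-(benzyloxy)-3-methoxyphenyl]cyclobutane-1-carboxylic acid (meso; acid trans to both aryls) | COc1cc([C@@H]2[C@@H](C(=O)O)[C@H](c3ccc(OCc4ccccc4)c(OC)c3)[C@@H]2C(=O)OC(C)(C)C)ccc1OCc1ccccc1 | intermediate
11 | methyl (S)-3-hydroxy-2-methylpropanoate | COC(=O)[C@@H](C)CO | starting material
12 | methyl (S)-3-[(tert-butyldiphenylsilyl)oxy]-2-methylpropanoate | COC(=O)[C@@H](C)CO[Si](c1ccccc1)(c1ccccc1)C(C)(C)C | intermediate
13 | (S)-3-[(tert-butyldiphenylsilyl)oxy]-2-methylpropanal | O=C[C@@H](C)CO[Si](c1ccccc1)(c1ccccc1)C(C)(C)C | intermediate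
14 | (R)-tert-butyl[(2-methylbut-3-en-1-yl)oxy]diphenylsilane | C=C[C@@H](C)CO[Si](c1ccccc1)(c1ccccc1)C(C)(C)C | intermediate
15 | (R)-2-methylbut-3-en-1-ol | C=C[C@@H](C)CO | intermediate
16 | (R)-2-methylbut-3-en-1-yl 4-methylbenzenesulfonate | C=C[C@@H](C)COS(=O)(=O)c1ccc(C)cc1 | intermediate
17 | but-2-yn-1-amine | CC#CCN | starting material
18 | N-[(R)-2-methylbut-3-en-1-yl]but-2-yn-1-amine | C=C[C@@H](C)CNCC#CC | intermediate
19 | methyl (but-2-yn-1-yl)[(R)-2-methylbut-3-en-1-yl]carbamate | C=C[C@@H](C)CN(CC#CC)C(=O)OC | intermediate
20 | alkyne–Co2(CO)6 complex of 19 (not isolated) | C=C[C@@H](C)CN(C(=O)OC)CC12C3(C)[Co]1(=C=O)(=C=O)(=C=O)[Co]23(=C=O)(=C=O)=C=O | intermediate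
21 | methyl (4R,4aR)-4,7-dimethyl-6-oxo-1,3,4,4a,5,6-hexahydro-2H-cyclopenta[c]pyridine-2-carboxylate | O=C1C[C@H]2C(CN(C(=O)OC)C[C@@H]2C)=C1C | intermediate
22 | methyl (4R,4aR,7S,7aS)-4,7-dimethyl-6-oxooctahydro-2H-cyclopenta[c]pyridine-2-carboxylate (C7 methyl on the concave face; not isolated) | O=C1C[C@H]2[C@H](CN(C(=O)OC)C[C@@H]2C)[C@@H]1C | intermediate
23 | methyl (4R,4aR,7R,7aS)-4,7-dimethyl-6-oxooctahydro-2H-cyclopenta[c]pyridine-2-carboxylate | O=C1C[C@H]2[C@H](CN(C(=O)OC)C[C@@H]2C)[C@H]1C | intermediate
24 | methyl (4R,4aR,6S,7R,7aS)-6-hydroxy-4,7-dimethyloctahydro-2H-cyclopenta[c]pyridine-2-carboxylate | O[C@H]1C[C@H]2[C@H](CN(C(=O)OC)C[C@@H]2C)[C@H]1C | intermediate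
25 | (4R,4aR,6S,7R,7aS)-2,4,7-trimethyloctahydro-1H-cyclopenta[c]pyridin-6-ol (hydroxyl cis to the C7 methyl) | O[C@H]1C[C@H]2[C@H](CN(C)C[C@@H]2C)[C@H]1C | intermediate
26 | 1-tert-butyl 3-[(4R,4aR,6S,7R,7aS)-2,4,7-trimethyloctahydro-1H-cyclopenta[c]pyridin-6-yl] 2,4-bis[4-(benzyloxy)-3-methoxyphenyl]cyclobutane-1,3-dicarboxylate | COc1cc([C@@H]2[C@@H](C(=O)O[C@H]3C[C@H]4[C@H](CN(C)C[C@@H]4C)[C@H]3C)[C@H](c3ccc(OCc4ccccc4)c(OC)c3)[C@@H]2C(=O)OC(C)(C)C)ccc1OCc1ccccc1 | intermediate
27 | 2,4-bis[4-(benzyloxy)-3-methoxyphenyl]-3-{[(4R,4aR,6S,7R,7aS)-2,4,7-trimethyloctahydro-1H-cyclopenta[c]pyridin-6-yl]oxycarbonyl}cyclobutane-1-carboxylic acid | COc1cc([C@@H]2[C@@H](C(=O)O[C@H]3C[C@H]4[C@H](CN(C)C[C@@H]4C)[C@H]3C)[C@H](c3ccc(OCc4ccccc4)c(OC)c3)[C@@H]2C(=O)O)ccc1OCc1ccccc1 | intermediate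
28 | 1-[(4R,4aR,6R,7R,7aS)-2,4,7-trimethyloctahydro-1H-cyclopenta[c]pyridin-6-yl] 3-[(4R,4aR,6S,7R,7aS)-2,4,7-trimethyloctahydro-1H-cyclopenta[c]pyridin-6-yl] 2,4-bis[4-(benzyloxy)-3-methoxyphenyl]cyclobutane-1,3-dicarboxylate | COc1cc([C@@H]2[C@@H](C(=O)O[C@H]3C[C@H]4[C@H](CN(C)C[C@@H]4C)[C@H]3C)[C@H](c3ccc(OCc4ccccc4)c(OC)c3)[C@@H]2C(=O)O[C@@H]2C[C@H]3[C@H](CN(C)C[C@@H]3C)[C@H]2C)ccc1OCc1ccccc1 | intermediate
29 | 1-[(4R,4aR,6R,7R,7aS)-2,4,7-trimethyloctahydro-1H-cyclopenta[c]pyridin-6-yl] 3-[(4R,4aR,6S,7R,7aS)-2,4,7-trimethyloctahydro-1H-cyclopenta[c]pyridin-6-yl] 2,4-bis(4-hydroxy-3-methoxyphenyl)cyclobutane-1,3-dicarboxylate (CNP0283097.4) | COc1cc([C@@H]2[C@@H](C(=O)O[C@H]3C[C@H]4[C@H](CN(C)C[C@@H]4C)[C@H]3C)[C@H](c3ccc(O)c(OC)c3)[C@@H]2C(=O)O[C@@H]2C[C@H]3[C@H](CN(C)C[C@@H]3C)[C@H]2C)ccc1O | target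

## Step count and least certain steps

Total step count: 20. Longest linear sequence: 15 steps (steps 6 to 16, then 17 to 20).

**Step 4 (key step).** Most likely to go wrong: β-scission of the biradical into two cinnamate-type alkenes, and attack of the trivalent-iodine reagent on the dialkoxyarenes (arene oxidation or iodonium formation) or dehydrogenation of the amine before amination. Both follow from a hot, strongly oxidising medium acting on a substrate with two electron-rich rings and two radical-stabilising groups. Fallback: separate N–N bond formation from oxidation. Starting from 6, t-BuONO in THF gives 2-tert-butyl 4-methyl 3,5-bis[4-(benzyloxy)-3-methoxyphenyl]-1-nitrosopyrrolidine-2,4-dicarboxylate F1. Zn in AcOH reduces it to 2-tert-butyl 4-methyl 1-amino-3,5-bis[4-(benzyloxy)-3-methoxyphenyl]pyrrolidine-2,4-dicarboxylate F2. Oxidation of F2 with HgO in CH2Cl2 at 0 °C generates the same 1,1-diazene at low temperature and without trivalent iodine, and the route is rejoined at 9.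

**Step 3.** Most likely to go wrong: insufficient exo preference, together with sluggish addition to an electron-rich cinnamate, since the endo transition state is the usual one with many metals. Fallback: reach the same relative configuration with an endo-selective catalyst and a Z-alkene. Starting from 3, a Still–Gennari olefination (methyl bis(2,2,2-trifluoroethyl)phosphonoacetate, KN(SiMe3)2, 18-crown-6, THF, −78 °C) gives methyl (Z)-3-[4-(benzyloxy)-3-methoxyphenyl]acrylate F3. Cycloaddition of 5 to F3 under AgOAc/PPh3/Et3N gives the all-cis adduct 2-tert-butyl 4-methyl (2S*,3S*,4S*,5R*)-3,5-bis[4-(benzyloxy)-3-methoxyphenyl]pyrrolidine-2,4-dicarboxylate F4. Its C4 ester, flanked by two cis aryl groups, is then epimerised with catalytic NaOMe in MeOH, and the route is rejoined at 6.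

**Step 13.** Most likely to go wrong: slow closure of the six-membered ring, so that the cobalt complex decomposes or oligomerises first, and erosion of the C4 to C4a induction. Fallback: a stepwise early-metal cyclisation under thermodynamic control. Starting from 19, Cp2ZrCl2/n-BuLi in THF (−78 °C → rt) forms reversibly the zirconabicycle methyl (4R,4aR)-6,6-bis(cyclopentadienyl)-4,7-dimethyl-6-zircona-1,3,4,4a,5,6-hexahydro-2H-cyclopenta[c]pyridine-2-carboxylate F5, in which the C4 methyl can settle equatorial. Carbonylation (CO, 1 atm, 0 °C) and quenching with aqueous HCl rejoin the route at 21; the carbamate carbonyl is the group to watch at low temperature.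

**Step 15.** Most likely to go wrong: hydride delivery from the convex face, because the concave face that the C7 methyl leaves open is shielded by ring B. Fallback: make the C6 epimer on purpose and invert it. Starting from 23, NaBH4 in MeOH gives methyl (4R,4aR,6R,7R,7aS)-6-hydroxy-4,7-dimethyloctahydro-2H-cyclopenta[c]pyridine-2-carboxylate F6. A Mitsunobu reaction with 4-nitrobenzoic acid (PPh3, DIAD) gives methyl (4R,4aR,6S,7R,7aS)-4,7-dimethyl-6-[(4-nitrobenzoyl)oxy]octahydro-2H-cyclopenta[c]pyridine-2-carboxylate F7, and K2CO3 in MeOH rejoins the route at 24.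

**Step 19.** Most likely to go wrong: elimination of the activated alcohol towards C6=C7, or failure of the crowded carboxylate to attack from the concave face. Fallback: form the Cd ester with retention from the C6-epimeric alcohol. F6 (from 23 as above) is reduced with LiAlH4 to (4R,4aR,6R,7R,7aS)-2,4,7-trimethyloctahydro-1H-cyclopenta[c]pyridin-6-ol F8. Acid 27 is converted into its acyl fluoride (cyanuric fluoride, pyridine), which is less prone to ketene formation, and acylates F8 with DMAP; the route is rejoined at 28.

## Further compounds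

F1 | step 4 | 2-tert-butyl 4-methyl (2S*,3S*,4R*,5R*)-3,5-bis[4-(benzyloxy)-3-methoxyphenyl]-1-nitrosopyrrolidine-2,4-dicarboxylate | COc1cc([C@@H]2[C@@H](C(=O)OC)[C@H](c3ccc(OCc4ccccc4)c(OC)c3)N(N=O)[C@@H]2C(=O)OC(C)(C)C)ccc1OCc1ccccc1
F2 | step 4 | 2-tert-butyl 4-methyl (2S*,3S*,4R*,5R*)-1-amino-3,5-bis[4-(benzyloxy)-3-methoxyphenyl]pyrrolidine-2,4-dicarboxylate | COc1cc([C@@H]2[C@@H](C(=O)OC)[C@H](c3ccc(OCc4ccccc4)c(OC)c3)N(N)[C@@H]2C(=O)OC(C)(C)C)ccc1OCc1ccccc1
F3 | step 3 | methyl (Z)-3-[4-(benzyloxy)-3-methoxyphenyl]acrylate | COc1cc(/C=C\C(=O)OC)ccc1OCc1ccccc1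
F4 | step 3 | 2-tert-butyl 4-methyl (2S*,3S*,4S*,5R*)-3,5-bis[4-(benzyloxy)-3-methoxyphenyl]pyrrolidine-2,4-dicarboxylate (all-cis; racemate) | COc1cc([C@@H]2[C@H](C(=O)OC)[C@H](c3ccc(OCc4ccccc4)c(OC)c3)N[C@@H]2C(=O)OC(C)(C)C)ccc1OCc1ccccc1
F5 | step 13 | methyl (4R,4aR)-6,6-bis(cyclopentadienyl)-4,7-dimethyl-6-zircona-1,3,4,4a,5,6-hexahydro-2H-cyclopenta[c]pyridine-2-carboxylate | CC1=C2CN(C(=O)OC)C[C@H](C)[C@H]2C[Zr]1(C1C=CC=C1)C1C=CC=C1
F6 | step 15 | methyl (4R,4aR,6R,7R,7aS)-6-hydroxy-4,7-dimethyloctahydro-2H-cyclopenta[c]pyridine-2-carboxylate | O[C@@H]1C[C@H]2[C@H](CN(C(=O)OC)C[C@@H]2C)[C@H]1C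
F7 | step 15 | methyl (4R,4aR,6S,7R,7aS)-4,7-dimethyl-6-[(4-nitrobenzoyl)oxy]octahydro-2H-cyclopenta[c]pyridine-2-carboxylate | O=C(O[C@H]1C[C@H]2[C@H](CN(C(=O)OC)C[C@@H]2C)[C@H]1C)c1ccc([N+](=O)[O-])cc1
F8 | step 19 | (4R,4aR,6R,7R,7aS)-2,4,7-trimethyloctahydro-1H-cyclopenta[c]pyridin-6-ol | O[C@@H]1C[C@H]2[C@H](CN(C)C[C@@H]2C)[C@H]1C
A1 | alternative 1 | N-methyl-N-[(R)-2-methylbut-3-en-1-yl]but-2-yn-1-amine | C=C[C@@H](C)CN(C)CC#CC
A2 | alternative 1 | (4R,4aR)-2,4,7-trimethyl-1,2,3,4,4a,5-hexahydro-6H-cyclopenta[c]pyridin-6-one | O=C1C[C@H]2C(CN(C)C[C@@H]2C)=C1C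
A3 | alternative 2 | tert-butyl 2-oxo-2H-pyran-5-carboxylate (tert-butyl coumalate) | O=C1C=CC(C(=O)OC(C)(C)C)=CO1
A4 | alternative 2 | tert-butyl 3-oxo-2-oxabicyclo[2.2.0]hex-5-ene-6-carboxylate (racemate; relative configuration shown) | O=C1O[C@H]2C(C(=O)OC(C)(C)C)=C[C@@H]12
A5 | alternative 2 | cis-3-(tert-butoxycarbonyl)cyclobutane-1-carboxylic acid | O=C(O)[C@H]1C[C@@H](C(=O)OC(C)(C)C)C1
A6 | alternative 2 | 1-(benzyloxy)-4-iodo-2-methoxybenzene | COc1cc(I)ccc1OCc1ccccc1
A7 | alternative 3 | 2-methyl-4-{1-[methyl(trimethylsilylmethyl)amino]propan-2-yl}cyclopent-2-en-1-one (configured as in A8 at the carbons that become C4 and C4a) | O=C1C[C@H]([C@@H](C)CN(C)C[Si](C)(C)C)C=C1C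
A8 | alternative 3 | (4R,4aR,7R,7aS)-2,4,7-trimethyloctahydro-6H-cyclopenta[c]pyridin-6-one | O=C1C[C@H]2[C@H](CN(C)C[C@@H]2C)[C@H]1C
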